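Retrosynthetic overview
1. The target is (2S)-4',7-dihydroxyflavan-(4β→8)-epiafzelechin-(4β→8)-epiafzelechin (units 1, 2, 3). The last operations are hydrogenolysis of nine benzyl ethers and a Friedel–Crafts C4(unit 1)–C8(unit 2) coupling with a flavan-4-ol made from (2S)-liquiritigenin.
2. The strategy rests on the C4(unit 2)–C8(unit 3) bond. C8 of unit 3 is the ring A carbon next to C8a, which carries the pyran oxygen O1. A phenol that holds C4 of unit 2 on one ortho carbon therefore has one free ortho carbon (the future C4a), and ring C of unit 3 can only be built there, so the 4→8 connectivity is fixed before that ring exists.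
3. Ring C of unit 3 is taken apart in this order: the C3 hydroxyl (hydroboration of a flav-3-ene, then oxidation and reduction to 2,3-cis), the C3=C4 bond (ring-closing metathesis of a 2-vinylphenyl 1-arylallyl ether), the O1–C2 bond (iridium-catalysed asymmetric allylic etherification) and the vinyl group (ortho-formylation, Wittig).
4. The phenol comes from Friedel–Crafts alkylation of 3,5-bis(benzyloxy)phenol by the C4 cation of benzylated (−)-epiafzelechin (DDQ activation of C4).
5. Ring order: all rings of units 1 and 2 and ring A of unit 3 come from the starting materials; the only ring made is ring C of unit 3 (step 11).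

Key step: step 11

Remark on descriptors: "4β" means that the bond at C4 is trans to the C2 aryl group of the same unit (in units 2 and 3 also trans to the C3 oxygen). The ether carbon of 14 and C2 of the flav-3-ene 15 are S by the CIP rules (aryl outranks the vinyl carbon); the same carbon becomes R once C3 carries oxygen (17 to 24), with no change in its spatial arrangement.
Assumption: the (Sa,Sc,Sc) antipode of the phosphoramidite is taken to give the (S)-ether in step 10, by the usual sense of induction of this catalyst family with cinnamyl carbonates; if a model phenol shows the opposite sense, the (Ra,Rc,Rc) ligand is used.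

Step 1
Reactants: 1 (−)-epiafzelechin
Product: 2 5,7,4'-tri-O-benzylepiafzelechin
Conditions: BnBr (3.3 equiv), K2CO3, DMF, 0 °C to rt, argon
Reagents that add atoms: benzyl bromide, BrCc1ccccc1
Why: Williamson etherification under carbonate base alkylates the three phenols and leaves the secondary 3-OH free, and mild conditions under argon should avoid epimerisation at C2.

Step 2
Reactants: 2 5,7,4'-tri-O-benzylepiafzelechin
Product: 3 5,7,4'-tri-O-benzyl-4β-(2-ethoxyethoxy)epiafzelechin (2R,3R,4S)
Conditions: DDQ (2 equiv), 2-ethoxyethanol (5 equiv), CH2Cl2, rt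
Reagents that add atoms: 2-ethoxyethanol, CCOCCO
Why: DDQ benzylic oxidation removes hydride from C4, which is activated by the ortho and para oxygens of ring A, and the alcohol traps the cation on the face trans to the 3-OH and the C2 aryl group, which sets C4 as the 4β ether.

Step 3
Reactants: 3 5,7,4'-tri-O-benzyl-4β-(2-ethoxyethoxy)epiafzelechin
Product: 4 3,5,7,4'-tetra-O-benzyl-4β-(2-ethoxyethoxy)epiafzelechin (2R,3R,4S)
Conditions: NaH, BnBr, Bu4NI (cat.), THF/DMF, 0 °C to rt
Reagents that add atoms: benzyl bromide, BrCc1ccccc1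
Why: Williamson etherification of the secondary alkoxide protects the unit 2 hydroxyl so that only the unit 3 hydroxyl is oxidised later, and the C4 ether is stable to base.

Step 4
Reactants: 4 3,5,7,4'-tetra-O-benzyl-4β-(2-ethoxyethoxy)epiafzelechin; 5 3,5-bis(benzyloxy)phenol (3 equiv)
Product: 6 3,5-bis(benzyloxy)-2-(3,5,7,4'-tetra-O-benzylepiafzelechin-4β-yl)phenol
Conditions: TMSOTf (0.2 equiv), CH2Cl2, −78 to −40 °C, then Et3N
Reagents that add atoms: none
Why: Friedel–Crafts alkylation: the Lewis acid ionises the C4 ether to the benzylic cation, the phenol attacks through a carbon ortho to OH (less shielded than the carbon between two benzyloxy groups, the same preference that directs benzylated flavans to C8 over C6), and approach anti to the 3-OBn and C2 aryl groups sets the 4β bond.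

Step 5
Reactants: 6 3,5-bis(benzyloxy)-2-(3,5,7,4'-tetra-O-benzylepiafzelechin-4β-yl)phenol
Product: 7 4,6-bis(benzyloxy)-2-hydroxy-3-(3,5,7,4'-tetra-O-benzylepiafzelechin-4β-yl)benzaldehyde
Conditions: MgCl2 (2 equiv), Et3N (4 equiv), (CH2O)n (6 equiv), THF, 65 °C
Reagents that add atoms: formaldehyde (as paraformaldehyde), C=O
Why: Casiraghi–Skattebøl ortho-formylation: the magnesium phenoxide delivers formaldehyde to the only free ortho carbon and a second formaldehyde oxidises the benzylic alkoxide by hydride transfer, so the non-phenolic ring A of unit 2 is not touched.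

Step 6
Reactants: 7 4,6-bis(benzyloxy)-2-hydroxy-3-(3,5,7,4'-tetra-O-benzylepiafzelechin-4β-yl)benzaldehyde
Product: 8 3,5-bis(benzyloxy)-2-(3,5,7,4'-tetra-O-benzylepiafzelechin-4β-yl)-6-vinylphenol
Conditions: Ph3PCH3Br (3 equiv), KOt-Bu (3 equiv), THF, 0 °C to rt; neutral work-up, used promptly
Reagents that add atoms: methyltriphenylphosphonium bromide, C[P+](c1ccccc1)(c1ccccc1)c1ccccc1.[Br-]
Why: Wittig methylenation with excess ylide (one equivalent is consumed as base by the phenol) converts the salicylaldehyde into the 2-vinylphenol, which is kept away from acid because electron-rich vinylphenols dimerise.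

Step 7
Reactants: 9 4-hydroxycinnamic acid
Product: 10 benzyl (E)-3-[4-(benzyloxy)phenyl]prop-2-enoate
Conditions: BnBr (2.3 equiv), K2CO3, DMF, 60 °C
Reagents that add atoms: benzyl bromide, BrCc1ccccc1
Why: Williamson etherification and carboxylate alkylation take place in one operation.

Step 8
Reactants: 10 benzyl (E)-3-[4-(benzyloxy)phenyl]prop-2-enoate
Product: 11 (E)-3-[4-(benzyloxy)phenyl]prop-2-en-1-ol
Conditions: i-Bu2AlH (4.5 equiv), CH2Cl2, −78 to 0 °C; aq. sodium potassium tartrate
Reagents that add atoms: none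
Why: Aluminium hydride reduction of the unsaturated ester is a clean 1,2-reduction to the allylic alcohol with the E alkene kept.

Step 9
Reactants: 11 (E)-3-[4-(benzyloxy)phenyl]prop-2-en-1-ol
Product: 12 (E)-3-[4-(benzyloxy)phenyl]prop-2-enyl methyl carbonate
Conditions: ClCO2Me, pyridine, CH2Cl2, 0 °C
Reagents that add atoms: methyl chloroformate, COC(=O)Cl
Why: Acylation of the primary alcohol gives the carbonate leaving group needed for allyl–iridium formation.

Step 10
Reactants: 8 3,5-bis(benzyloxy)-2-(3,5,7,4'-tetra-O-benzylepiafzelechin-4β-yl)-6-vinylphenol; 12 (E)-3-[4-(benzyloxy)phenyl]prop-2-enyl methyl carbonate (1.5 equiv)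
Product: 14 (S)-1-(4-benzyloxyphenyl)prop-2-enyl ether of phenol 8, via lithium phenoxide 13 (not isolated)
Conditions: LiN(SiMe3)2 (1.0 equiv), THF, 0 °C; then 12, [Ir(cod)Cl]2 (4 mol %), (Sa,Sc,Sc)-(1,1'-binaphthalene-2,2'-diyl) N,N-bis(1-phenylethyl)phosphoramidite (8 mol %, catalyst pre-activated with n-PrNH2), THF, 25–40 °C; Et3N-deactivated silica
Reagents that add atoms: lithium bis(trimethylsilyl)amide, [Li+].C[Si](C)(C)[N-][Si](C)(C)C (lithium of 13 only)
Why: Iridium-catalysed asymmetric allylic etherification: the phenoxide attacks the aryl-substituted terminus of the allyl–iridium complex to give the branched ether, and the ligand fixes the face of attack and thereby the S ether carbon (the future C2 of unit 3).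

Step 11
Reactants: 14 (S)-1-(4-benzyloxyphenyl)prop-2-enyl ether of phenol 8
Product: 15 benzylated dimer with unit 3 as its flav-3-ene: (2S)-5,7-bis(benzyloxy)-2-(4-benzyloxyphenyl)-8-(3,5,7,4'-tetra-O-benzylepiafzelechin-4β-yl)-2H-chromene
Conditions: second-generation Grubbs catalyst RuCl2(=CHPh)(PCy3)(H2IMes) (5–10 mol %), 1,4-benzoquinone (10 mol %), CH2Cl2 (0.005 M), 40 °C
Reagents that add atoms: none
Why: The ruthenium alkylidene first exchanges onto the unhindered terminal alkene of the allyl ether, then adds across the ortho vinyl group in a [2+2] step to a ruthenacyclobutane that cycloreverts to the C3=C4 alkene and a ruthenium methylidene, so ethylene is the only by-product. The closest known reaction is ring-closing metathesis of 2-vinylphenyl allyl ethers to 2H-chromenes, including 2-aryl cases prepared by asymmetric allylic etherification. Ring C of unit 3 closes as a six-membered ring by joining C3 (from the allyl group) to C4 (from the styrene), and the ring enforces the cis alkene. No stereocentre is formed; C2 was fixed in step 10 and is carried through unchanged. The selectivity needed is metathesis over ruthenium hydride-mediated migration of the allyl double bond toward C2, which would erase that centre or lead to a benzofuran; fast closure of an unstrained six-membered ring, high dilution, moderate temperature and the benzoquinone hydride scavenger should secure it. There is no regiochemical choice, because the ether oxygen has one ortho carbon with a vinyl group and the other is occupied by C4 of unit 2.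

Step 12
Reactants: 15 benzylated dimer with unit 3 as its flav-3-ene
Product: 17 (3,5,7,4'-tetra-O-benzylepiafzelechin)-(4β→8)-(5,7,4'-tri-O-benzylafzelechin) [unit 3 2R,3S], via unit 3 C3 alkylborane 16 (not isolated)
Conditions: BH3·THF (3 equiv), THF, 0 °C to rt; then 3 M NaOH, 30% H2O2, 0 °C to rt
Reagents that add atoms: borane–tetrahydrofuran, B.C1CCOC1 (boron of 16); hydrogen peroxide, OO (oxygen of 17)
Why: Hydroboration–oxidation: boron adds to C3 and hydrogen to the benzylic C4 of the electron-rich styrene-type alkene, syn addition occurs on the face anti to the C2 aryl group, and oxidation with retention gives the 2,3-trans 3-ol.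

Step 13
Reactants: 17 (3,5,7,4'-tetra-O-benzylepiafzelechin)-(4β→8)-(5,7,4'-tri-O-benzylafzelechin)
Product: 18 unit 3 flavan-3-one of the benzylated dimer (unit 3 2R)
Conditions: Dess–Martin periodinane (1.5 equiv), NaHCO3, wet CH2Cl2, rt
Reagents that add atoms: none
Why: Dess–Martin oxidation of the only free alcohol under buffered, near-neutral conditions gives the flavan-3-one without enolising C2.

Step 14
Reactants: 18 unit 3 flavan-3-one of the benzylated dimer
Product: 19 (3,5,7,4'-tetra-O-benzylepiafzelechin)-(4β→8)-(5,7,4'-tri-O-benzylepiafzelechin) [unit 3 2R,3R]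
Conditions: Li[s-Bu3BH] (1.5 equiv), LiBr, THF, −78 °C; then NaOH, H2O2 work-up
Reagents that add atoms: none
Why: Bulky trialkylborohydride reduction delivers hydride to the ketone face opposite the C2 aryl group, which places the new 3-OH cis to that aryl (2,3-cis), and the low temperature keeps C2 from epimerising.

Step 15
Reactants: 20 (2S)-liquiritigenin
Product: 21 (2S)-7,4'-di-O-benzylliquiritigenin
Conditions: BnOH (2.4 equiv), PPh3 (2.4 equiv), diisopropyl azodicarboxylate (2.4 equiv), THF, 0 °C to rt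
Reagents that add atoms: benzyl alcohol, OCc1ccccc1
Why: Mitsunobu etherification benzylates both phenols without a free base, which avoids the base-induced ring opening to the chalcone that would racemise C2 of a 5-deoxyflavanone.

Step 16
Reactants: 21 (2S)-7,4'-di-O-benzylliquiritigenin
Product: 22 (2S,4S)-7-benzyloxy-2-(4-benzyloxyphenyl)chroman-4-ol (2,4-cis expected as major isomer)
Conditions: NaBH4, THF/MeOH, 0 °C
Reagents that add atoms: none
Why: Borohydride reduction of the ketone gives the flavan-4-ol, and the C4 configuration is irrelevant because the centre is ionised in the next step.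

Step 17
Reactants: 19 (3,5,7,4'-tetra-O-benzylepiafzelechin)-(4β→8)-(5,7,4'-tri-O-benzylepiafzelechin); 22 (2S,4S)-7-benzyloxy-2-(4-benzyloxyphenyl)chroman-4-ol (1.1 equiv, added slowly)
Product: 23 nona-O-benzyl trimer: [(2S,4R)-7,4'-di-O-benzylflavan]-(4β→8)-(3,5,7,4'-tetra-O-benzylepiafzelechin)-(4β→8)-(5,7,4'-tri-O-benzylepiafzelechin)
Conditions: TMSOTf (0.2 equiv), 4 Å MS, CH2Cl2, −40 to 0 °C, then Et3N
Reagents that add atoms: none
Why: Friedel–Crafts alkylation: the para-alkoxy-stabilised C4 cation of unit 1 should be attacked by C8 of unit 2 (the only free ring carbon flanked by one rather than two benzyloxy groups, and the usual site of chain extension in benzylated oligoflavans) on the face anti to the C2 aryl group, which sets the 2,4-trans (4R) centre.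

Step 18
Reactants: 23 nona-O-benzyl trimer
Product: 24 CNP0257624.1, (2S)-4',7-dihydroxyflavan-(4β→8)-epiafzelechin-(4β→8)-epiafzelechin
Conditions: H2 (1 atm), Pd(OH)2/C, THF/MeOH/H2O, rt
Reagents that add atoms: none
Why: Hydrogenolysis cleaves the nine benzyl ethers under neutral conditions that should leave the two interflavan bonds and the pyran C–O bonds intact.

Compound list
1 | (−)-epiafzelechin, (2R,3R)-2-(4-hydroxyphenyl)chromane-3,5,7-triol | Oc1cc(O)c2c(c1)O[C@H](c1ccc(O)cc1)[C@H](O)C2 | starting material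
2 | 5,7,4'-tri-O-benzylepiafzelechin, (2R,3R)-5,7-bis(benzyloxy)-2-(4-benzyloxyphenyl)chroman-3-ol | c1c(OCc5ccccc5)cc(OCc5ccccc5)c2c1O[C@H](c1ccc(OCc5ccccc5)cc1)[C@H](O)C2 | intermediate
3 | 5,7,4'-tri-O-benzyl-4β-(2-ethoxyethoxy)epiafzelechin (2R,3R,4S; 4-alkoxy trans to 3-OH) | c1c(OCc5ccccc5)cc(OCc5ccccc5)c2c1O[C@H](c1ccc(OCc5ccccc5)cc1)[C@H](O)[C@H]2OCCOCC | intermediate
4 | 3,5,7,4'-tetra-O-benzyl-4β-(2-ethoxyethoxy)epiafzelechin (2R,3R,4S) | c1c(OCc5ccccc5)cc(OCc5ccccc5)c2c1O[C@H](c1ccc(OCc5ccccc5)cc1)[C@H](OCc5ccccc5)[C@H]2OCCOCC | intermediate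
5 | 3,5-bis(benzyloxy)phenol | Oc1cc(OCc2ccccc2)cc(OCc2ccccc2)c1 | starting material
6 | 3,5-bis(benzyloxy)-2-(3,5,7,4'-tetra-O-benzylepiafzelechin-4β-yl)phenol | c1c(OCc5ccccc5)cc(OCc5ccccc5)c2c1O[C@H](c1ccc(OCc5ccccc5)cc1)[C@H](OCc5ccccc5)[C@H]2c1c(OCc5ccccc5)cc(OCc5ccccc5)cc1O | intermediate
7 | 4,6-bis(benzyloxy)-2-hydroxy-3-(3,5,7,4'-tetra-O-benzylepiafzelechin-4β-yl)benzaldehyde | c1c(OCc5ccccc5)cc(OCc5ccccc5)c2c1O[C@H](c1ccc(OCc5ccccc5)cc1)[C@H](OCc5ccccc5)[C@H]2c1c(OCc5ccccc5)cc(OCc5ccccc5)c(C=O)c1O | intermediate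
8 | 3,5-bis(benzyloxy)-2-(3,5,7,4'-tetra-O-benzylepiafzelechin-4β-yl)-6-vinylphenol | c1c(OCc5ccccc5)cc(OCc5ccccc5)c2c1O[C@H](c1ccc(OCc5ccccc5)cc1)[C@H](OCc5ccccc5)[C@H]2c1c(OCc5ccccc5)cc(OCc5ccccc5)c(C=C)c1O | intermediate
9 | 4-hydroxycinnamic acid | OC(=O)/C=C/c1ccc(O)cc1 | starting material
10 | benzyl (E)-3-[4-(benzyloxy)phenyl]prop-2-enoate | O=C(OCc1ccccc1)/C=C/c1ccc(OCc2ccccc2)cc1 | intermediate
11 | (E)-3-[4-(benzyloxy)phenyl]prop-2-en-1-ol | OC/C=C/c1ccc(OCc2ccccc2)cc1 | intermediate
12 | (E)-3-[4-(benzyloxy)phenyl]prop-2-enyl methyl carbonate | COC(=O)OC/C=C/c1ccc(OCc2ccccc2)cc1 | intermediate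
13 | lithium 3,5-bis(benzyloxy)-2-(3,5,7,4'-tetra-O-benzylepiafzelechin-4β-yl)-6-vinylphenoxide (not isolated) | c1c(OCc5ccccc5)cc(OCc5ccccc5)c2c1O[C@H](c1ccc(OCc5ccccc5)cc1)[C@H](OCc5ccccc5)[C@H]2c1c(OCc5ccccc5)cc(OCc5ccccc5)c(C=C)c1[O-].[Li+] | intermediate
14 | metathesis precursor: benzylated unit 2 bearing at C4β the 2-vinylphenyl (S)-1-(4-benzyloxyphenyl)prop-2-enyl ether | c1c(OCc5ccccc5)cc(OCc5ccccc5)c2c1O[C@H](c1ccc(OCc5ccccc5)cc1)[C@H](OCc5ccccc5)[C@H]2c1c(OCc5ccccc5)cc(OCc5ccccc5)c(C=C)c1O[C@H](c1ccc(OCc5ccccc5)cc1)C=C | intermediate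
15 | benzylated dimer with unit 3 as its (2S)-flav-3-ene | c1c(OCc5ccccc5)cc(OCc5ccccc5)c2c1O[C@H](c1ccc(OCc5ccccc5)cc1)[C@H](OCc5ccccc5)[C@H]2c1c(OCc5ccccc5)cc(OCc5ccccc5)c2c1O[C@H](c1ccc(OCc5ccccc5)cc1)C=C2 | intermediate
16 | unit 3 C3 alkylborane (BH2 at C3 trans to the C2 aryl group, H at C4; not isolated) | c1c(OCc5ccccc5)cc(OCc5ccccc5)c2c1O[C@H](c1ccc(OCc5ccccc5)cc1)[C@H](OCc5ccccc5)[C@H]2c1c(OCc5ccccc5)cc(OCc5ccccc5)c2c1O[C@H](c1ccc(OCc5ccccc5)cc1)[C@@H](B)C2 | intermediate
17 | (3,5,7,4'-tetra-O-benzylepiafzelechin)-(4β→8)-(5,7,4'-tri-O-benzylafzelechin), unit 3 2R,3S (2,3-trans) | c1c(OCc5ccccc5)cc(OCc5ccccc5)c2c1O[C@H](c1ccc(OCc5ccccc5)cc1)[C@H](OCc5ccccc5)[C@H]2c1c(OCc5ccccc5)cc(OCc5ccccc5)c2c1O[C@H](c1ccc(OCc5ccccc5)cc1)[C@@H](O)C2 | intermediate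
18 | unit 3 flavan-3-one of the benzylated dimer, unit 3 2R | c1c(OCc5ccccc5)cc(OCc5ccccc5)c2c1O[C@H](c1ccc(OCc5ccccc5)cc1)[C@H](OCc5ccccc5)[C@H]2c1c(OCc5ccccc5)cc(OCc5ccccc5)c2c1O[C@H](c1ccc(OCc5ccccc5)cc1)C(=O)C2 | intermediate
19 | (3,5,7,4'-tetra-O-benzylepiafzelechin)-(4β→8)-(5,7,4'-tri-O-benzylepiafzelechin), unit 3 2R,3R (2,3-cis) | c1c(OCc5ccccc5)cc(OCc5ccccc5)c2c1O[C@H](c1ccc(OCc5ccccc5)cc1)[C@H](OCc5ccccc5)[C@H]2c1c(OCc5ccccc5)cc(OCc5ccccc5)c2c1O[C@H](c1ccc(OCc5ccccc5)cc1)[C@H](O)C2 | intermediate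
20 | (2S)-liquiritigenin | O=C1C[C@@H](c2ccc(O)cc2)Oc2cc(O)ccc21 | starting material
21 | (2S)-7,4'-di-O-benzylliquiritigenin | O=C1C[C@@H](c2ccc(OCc3ccccc3)cc2)Oc2cc(OCc3ccccc3)ccc21 | intermediate
22 | (2S,4S)-7-benzyloxy-2-(4-benzyloxyphenyl)chroman-4-ol (2,4-cis) | O[C@H]1C[C@@H](c2ccc(OCc3ccccc3)cc2)Oc2cc(OCc3ccccc3)ccc21 | intermediate
23 | nona-O-benzyl trimer, unit 1 (2S,4R), unit 3 3-OH free | c5ccccc5COc1ccc([C@@H]2C[C@@H](c3c(OCc5ccccc5)cc(OCc5ccccc5)c4c3O[C@H](c3ccc(OCc5ccccc5)cc3)[C@H](OCc5ccccc5)[C@H]4c3c(OCc5ccccc5)cc(OCc5ccccc5)c4c3O[C@H](c3ccc(OCc5ccccc5)cc3)[C@H](O)C4)c3ccc(OCc5ccccc5)cc3O2)cc1 | intermediate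
24 | CNP0257624.1, (2S)-4',7-dihydroxyflavan-(4β→8)-epiafzelechin-(4β→8)-epiafzelechin | Oc1ccc([C@@H]2C[C@@H](c3c(O)cc(O)c4c3O[C@H](c3ccc(O)cc3)[C@H](O)[C@H]4c3c(O)cc(O)c4c3O[C@H](c3ccc(O)cc3)[C@H](O)C4)c3ccc(O)cc3O2)cc1 | target

Total step count: 18
Longest linear sequence: 13 steps (steps 1–6, 10–14, 17, 18, from 1 to 24)

Steps most likely to fail

Step 10. The phenoxide has substituents on both ortho carbons, one of them the bulky unit 2, so its attack on the allyl–iridium complex may be slow. That would allow linear ether formation, loss of catalyst control through a mismatched pairing with the chiral phenoxide, or ionisation of the acid-sensitive product. The fallback sets out from 8 and comes back at 14 and gives up catalyst control of the ether carbon. Methyl 2-[4-(benzyloxy)phenyl]acetate is brominated through its enolate (LiN(SiMe3)2, then N-bromosuccinimide, THF, −78 °C) to methyl 2-bromo-2-[4-(benzyloxy)phenyl]acetate F1. Williamson alkylation of 8 with F1 (Cs2CO3, DMF, rt) gives the methyl 2-aryloxy-2-[4-(benzyloxy)phenyl]acetate F2 as both epimers at the new carbon. Reduction with i-Bu2AlH at −78 °C gives the aldehyde F3, and Wittig methylenation (Ph3PCH3Br, KOt-Bu, THF) gives 14 together with its ether-carbon epimer F4, which is removed by chromatography.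

Step 11. Closure onto the crowded, doubly ortho-substituted styrene may be slower than catalyst decay to ruthenium hydrides. That would lead to migration of the allyl double bond, loss of the C2 configuration, or stalling. The fallback sets out from 6 and 11 and comes back at 15 without any metathesis. MnO2 oxidation of 11 (CH2Cl2, rt) gives (E)-3-[4-(benzyloxy)phenyl]prop-2-enal F5. Heating 6 with F5, PhB(OH)2 and catalytic propionic acid in toluene with removal of water forms the 2-phenyl-4H-1,3,2-benzodioxaborin F6 at the only free ortho carbon. F6 fragments to an ortho-quinone methide, which closes by oxa-6π electrocyclisation to the 2-aryl-2H-chromene. This gives 15 and its C2 epimer F7 without stereocontrol; the two are separated by chromatography and 15 continues with step 12.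

Step 17. The unit 1 cation may be intercepted by the C6 carbons or by a second molecule of product, may add with incomplete trans selectivity at its C4, or may be lost to self-condensation and elimination to the flav-3-ene before it meets 19. The fallback sets out from 22 and 19 and comes back at 23, and replaces the acid-ionised alcohol by a stored thioether activated with a thiophilic salt. 22 is treated with 2-mercaptobenzothiazole and catalytic BF3·OEt2 (CH2Cl2, 0 °C) to give (2S)-4-(1,3-benzothiazol-2-ylsulfanyl)-7-benzyloxy-2-(4-benzyloxyphenyl)chromane F8, which is purified. F8 and 19 are then combined in equimolar amounts with AgBF4 (THF/CH2Cl2, 0 °C), which should release the cation slowly and without a protic or oxophilic acid that could reopen the interflavan bonds, to give 23.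

Further compounds
F1 | step 10 | methyl 2-bromo-2-[4-(benzyloxy)phenyl]acetate | COC(=O)C(Br)c1ccc(OCc2ccccc2)cc1
F2 | step 10 | methyl 2-aryloxy-2-[4-(benzyloxy)phenyl]acetate from 8 (both epimers at the new carbon) | c1c(OCc5ccccc5)cc(OCc5ccccc5)c2c1O[C@H](c1ccc(OCc5ccccc5)cc1)[C@H](OCc5ccccc5)[C@H]2c1c(OCc5ccccc5)cc(OCc5ccccc5)c(C=C)c1OC(C(=O)OC)c1ccc(OCc5ccccc5)cc1
F3 | step 10 | 2-aryloxy-2-[4-(benzyloxy)phenyl]acetaldehyde from F2 (both epimers) | c1c(OCc5ccccc5)cc(OCc5ccccc5)c2c1O[C@H](c1ccc(OCc5ccccc5)cc1)[C@H](OCc5ccccc5)[C@H]2c1c(OCc5ccccc5)cc(OCc5ccccc5)c(C=C)c1OC(C=O)c1ccc(OCc5ccccc5)cc1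
F4 | step 10 | ether-carbon epimer of 14, (R)-1-(4-benzyloxyphenyl)prop-2-enyl ether | c1c(OCc5ccccc5)cc(OCc5ccccc5)c2c1O[C@H](c1ccc(OCc5ccccc5)cc1)[C@H](OCc5ccccc5)[C@H]2c1c(OCc5ccccc5)cc(OCc5ccccc5)c(C=C)c1O[C@@H](c1ccc(OCc5ccccc5)cc1)C=C
F5 | step 11 | (E)-3-[4-(benzyloxy)phenyl]prop-2-enal | O=C/C=C/c1ccc(OCc2ccccc2)cc1
F6 | step 11 | 2-phenyl-4-[(E)-2-(4-benzyloxyphenyl)vinyl]-4H-1,3,2-benzodioxaborin formed from 6 (not isolated) | c1c(OCc5ccccc5)cc(OCc5ccccc5)c2c1O[C@H](c1ccc(OCc5ccccc5)cc1)[C@H](OCc5ccccc5)[C@H]2c1c(OCc5ccccc5)cc(OCc5ccccc5)c3c1OB(c1ccccc1)OC3/C=C/c1ccc(OCc5ccccc5)cc1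
F7 | step 11 | C2 epimer of 15 in unit 3, (2R)-flav-3-ene | c1c(OCc5ccccc5)cc(OCc5ccccc5)c2c1O[C@H](c1ccc(OCc5ccccc5)cc1)[C@H](OCc5ccccc5)[C@H]2c1c(OCc5ccccc5)cc(OCc5ccccc5)c2c1O[C@@H](c1ccc(OCc5ccccc5)cc1)C=C2
F8 | step 17 | (2S)-4-(1,3-benzothiazol-2-ylsulfanyl)-7-benzyloxy-2-(4-benzyloxyphenyl)chromane (C4 epimers) | c1ccc2sc(SC3C[C@@H](c4ccc(OCc5ccccc5)cc4)Oc4cc(OCc5ccccc5)ccc43)nc2c1
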